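The cyclopentane C1–C2–C3–C3a–C7a, with the side chain on C3, is treated as a cyclohexene that has lost one ring carbon to the exocyclic position C1'. Ozonolysis of the cyclohexene of a trans-fused bromodecalin, followed by amine-catalysed aldol condensation, forms C2–C3, closes the five-membered ring and delivers C1' as a formyl handle in one operation. The precursor is a trans-octalin already carrying the C4 carbinol (as its triethylsilyl ether), the equatorial C7 bromide and the C7a methyl. Its para-disposed C4/C7 functions come from a Diels–Alder adduct of butadiene and a methoxy-methylquinone. The aldehyde is then extended to the dienyl chain by Grignard addition, Johnson–Claisen rearrangement and Wittig olefination.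

Key step: step 9

Remark on labels: C1–C7a and C1'–C6' are the atoms of the target (C3 carries the chain, C4 the carbinol, C7 bromine, C7a the angular methyl); the bicyclic compounds of steps 1–8 are named with naphthalene locants.
Assumption: the (R)-configured oxazaborolidinium catalyst of step 1 is taken to give the (4aS,8aR) adduct; if the facial sense were the opposite, its antipode would be used and nothing else changes.

Step 1
Reactants: 1 2-methoxy-5-methyl-1,4-benzoquinone; 2 buta-1,3-diene
Product: 3 (4aS,8aR)-2-methoxy-4a-methyl-4a,5,8,8a-tetrahydronaphthalene-1,4-dione (cis-fused)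
Conditions: (3aR)-1-(2-methylphenyl)-3,3-diphenyltetrahydro-1H,3H-pyrrolo[1,2-c][1,3,2]oxazaborole (20 mol %), HNTf2 (18 mol %), CH2Cl2, −78 → −40 °C
Reagents that add atoms: none
Why: Lewis-acid-catalysed enantioselective Diels–Alder reaction in which the diene adds to the methyl-bearing C5=C6 bond because the methoxy-bearing alkene is a deactivated vinylogous ester, suprafacial addition gives the cis fusion, and the chiral oxazaborolidinium ion blocks one quinone face so that the quaternary carbon (future C7a) is formed as S.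

Step 2
Reactants: 3
Product: 5 (4aS,8aS)-2-methoxy-4a-methyl-4a,5,8,8a-tetrahydronaphthalene-1,4-dione (trans-fused), via sodium enolate 4 (not isolated)
Conditions: NaOH (1 M aq, 1.1 equiv), dioxane, 0 °C, N2; then HCl (1 M) to pH 3
Reagents that add atoms: none
Why: Base-mediated epimerisation through the only available enolate (C1–C8a; the quaternary C4a rules out aromatisation), in which reprotonation of C8a anti to the adjacent angular methyl should give the trans-fused dione and so the future C3a–H anti to the C7a methyl.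

Step 3
Reactants: 5
Product: 7 (4aS,8aS)-4a-methyl-2,3,4a,5,8,8a-hexahydronaphthalene-1,4-dione, via methoxy-dione 6 (not isolated)
Conditions: SmI2 (4.5 equiv), THF/MeOH (10:1), −78 → −20 °C
Reagents that add atoms: none
Why: Electron-transfer reduction with SmI2, first saturating the ene-dione and then cleaving the C–O bond of the resulting α-methoxy ketone, both standard reactions of this reagent that run cold and without base and so leave the epimerisable C8a centre and the isolated alkene alone; no stereocentre is created.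

Step 4
Reactants: 7
Product: 8 (4R,4aS,8aS)-4-hydroxy-4,8a-dimethyl-3,4,4a,5,8,8a-hexahydronaphthalen-1(2H)-one
Conditions: MeMgBr (1.1 equiv), THF/toluene, −78 °C
Reagents that add atoms: methylmagnesium bromide, C[Mg]Br
Why: Grignard 1,2-addition that should favour the carbonyl next to the ring-fusion CH (C1 of 7) over the one flanked by the quaternary carbon, with the syn-axial angular methyl blocking axial approach so that methyl enters equatorially and the hydroxyl of the new carbinol (R, future C4) ends axial, cis to the angular methyl.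

Step 5
Reactants: 8
Product: 9 (4R,4aS,8aS)-4,8a-dimethyl-4-(triethylsilyloxy)-3,4,4a,5,8,8a-hexahydronaphthalen-1(2H)-one
Conditions: Et3SiOTf (1.3 equiv), 2,6-lutidine, CH2Cl2, −78 → 0 °C
Reagents that add atoms: triethylsilyl trifluoromethanesulfonate, CC[Si](CC)(CC)OS(=O)(=O)C(F)(F)F
Why: Silyl triflate silylation of a hindered tertiary alcohol, chosen so that in step 9 the oxygen cannot capture the formyl group generated γ to it as a lactol, and so that it neither consumes base in step 6 nor ionises under the acidic conditions of step 12.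

Step 6
Reactants: 9
Product: 10 (4R,4aS,8aS)-4,8a-dimethyl-4-(triethylsilyloxy)-3,4,4a,5,8,8a-hexahydronaphthalen-1-yl trifluoromethanesulfonate
Conditions: KN(SiMe3)2 (1.2 equiv), THF, −78 °C; PhNTf2, −78 → 0 °C
Reagents that add atoms: N-phenylbis(trifluoromethanesulfonimide), O=S(=O)(N(c1ccccc1)S(=O)(=O)C(F)(F)F)C(F)(F)F
Why: Enolate O-sulfonylation to an enol triflate, regiochemically unambiguous because the ketone has α-hydrogens only at C2 (C8a is quaternary).

Step 7
Reactants: 10
Product: 11 (4R,4aS,8aS)-1-bromo-4,8a-dimethyl-4-(triethylsilyloxy)-3,4,4a,5,8,8a-hexahydronaphthalene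
Conditions: Ni(OAc)2·4H2O (10 mol %), 1,5-cyclooctadiene (20 mol %), Zn (20 mol %), LiBr (2 equiv), DMA/THF, 23 °C
Reagents that add atoms: lithium bromide, [Li+].[Br-]
Why: Nickel-catalysed triflate-to-bromide exchange of an enol triflate (oxidative addition to zerovalent nickel formed by zinc, anion exchange with bromide, C–Br reductive elimination), a mild known reaction that keeps the alkene position and tolerates the silyl ether and the isolated cyclohexene.

Step 8
Reactants: 11
Product: 12 (1S,4R,4aS,8aS)-1-bromo-4,8a-dimethyl-4-(triethylsilyloxy)-1,2,3,4,4a,5,8,8a-octahydronaphthalene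
Conditions: Mn(dpm)3 (10 mol %; dpm = 2,2,6,6-tetramethylheptane-3,5-dionate), PhSiH3, t-BuOOH, i-PrOH, 23 °C
Reagents that add atoms: none
Why: Metal-hydride hydrogen-atom-transfer hydrogenation of a haloalkene in which H• goes to C2 to give the bromine-stabilised C1 radical next to the quaternary carbon, which takes its second hydrogen axially on the face anti to the angular methyl so that bromine ends equatorial (1S), while the 1,2-disubstituted cyclohexene, which could only give an unstabilised secondary radical, should react much more slowly.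

Step 9
Reactants: 12
Product: 15 (3aS,4R,7S,7aS)-7-bromo-4,7a-dimethyl-4-(triethylsilyloxy)-3a,4,5,6,7,7a-hexahydro-1H-indene-3-carbaldehyde, via ozonide 13 (not isolated), via seco-dialdehyde 14 (not isolated)
Conditions: O3, CH2Cl2, −78 °C; Me2S, −78 → 23 °C; then piperidine (0.3 equiv), AcOH (0.3 equiv), toluene, 60 °C
Reagents that add atoms: ozone, [O-][O+]=O
Why: Ozone adds to the only alkene and the resulting ozonide 13 is reduced by Me2S to seco-dialdehyde 14, whose two CH2CHO arms sit trans-diequatorial on C3a and C7a. Piperidinium acetate then converts the C3a-arm aldehyde into its enamine, the enamine α-carbon (C3) adds to the formyl carbon of the C7a arm (C2), and elimination from the adduct gives the conjugated C2=C3 enal with the former alkene carbon as the C1' formyl group. The closest known reaction type is the ozonolysis/amine-salt aldol condensation that contracts cyclohexenes to cyclopent-1-ene-1-carbaldehydes. The five-membered ring C1–C2–C3–C3a–C7a closes in the 5-(enolexo)-exo-trig mode, and no stereocentre is created, C3a, C4, C7 and C7a being out of reach of either enolisation. The step needs regioselectivity between the two arms: C3 is bonded to the tertiary C3a whereas the competing C1 is neopentylic to the quaternary C7a, so C–C bond formation from the C3a arm should be faster. The silyl ether secures this by preventing the C4 oxygen from closing onto the C3a-arm aldehyde as a lactol, which would withdraw exactly the arm that has to act as the nucleophile.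

Step 10
Reactants: 15
Product: 17 (3R,3aS,4R,7S,7aS)-7-bromo-4,7a-dimethyl-4-(triethylsilyloxy)octahydro-1H-indene-3-carbaldehyde, via C3-epimeric aldehyde 16 (not isolated)
Conditions: [(Ph3P)CuH]6 (0.4 equiv), H2O (3 equiv), benzene/THF, 23 °C; filtration through SiO2; then DBU (0.3 equiv), CH2Cl2, 23 °C
Reagents that add atoms: none
Why: Copper hydride conjugate reduction of the enal (hydride to C2, protonation of the enolate at C3) followed by base equilibration of the α-stereocentre, which should place the formyl group cis to H-3a (3R) because the opposite position is almost eclipsed with the fully substituted C4.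

Step 11
Reactants: 17
Product: 18 1-[(3R,3aS,4R,7S,7aS)-7-bromo-4,7a-dimethyl-4-(triethylsilyloxy)octahydro-1H-inden-3-yl]-2-methylprop-2-en-1-ol (both carbinol epimers)
Conditions: CH2=C(CH3)MgBr (1.5 equiv), THF, −78 °C
Reagents that add atoms: isopropenylmagnesium bromide, CC(=C)[Mg]Br
Why: Grignard addition to an aldehyde at low temperature, where carbonyl addition outruns α-deprotonation so that C3 is preserved; the new carbinol centre forms as a mixture, which is immaterial because it is destroyed in step 12.

Step 12
Reactants: 18; 19 triethyl orthoacetate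
Product: 22 ethyl (4E)-5-[(3S,3aS,4R,7S,7aS)-7-bromo-4,7a-dimethyl-4-(triethylsilyloxy)octahydro-1H-inden-3-yl]-4-methylpent-4-enoate, via mixed orthoester 20 (not isolated), via ketene acetal 21 (not isolated)
Conditions: MeC(OEt)3 (6 equiv), EtCO2H (0.1 equiv), xylene, 140 °C, EtOH distilled off
Reagents that add atoms: none
Why: Johnson–Claisen rearrangement in which acid-catalysed exchange and loss of ethanol give the allyl ketene acetal, whose chair-like [3,3]-sigmatropic shift with the bulky hydrindanyl group equatorial forms the C3'–C4' bond and the E-configured trisubstituted C1'=C2' alkene from either carbinol epimer.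

Step 13
Reactants: 22
Product: 23 (4E)-5-[(3S,3aS,4R,7S,7aS)-7-bromo-4,7a-dimethyl-4-(triethylsilyloxy)octahydro-1H-inden-3-yl]-4-methylpent-4-enal
Conditions: i-Bu2AlH (1.1 equiv), CH2Cl2, −78 °C; aq. potassium sodium tartrate
Reagents that add atoms: none
Why: Partial reduction of an ester with a dialkylaluminium hydride, whose tetrahedral aluminium hemiacetal persists at −78 °C and releases the aldehyde only on work-up, while the hindered secondary bromide and the silyl ether are inert.

Step 14
Reactants: 23
Product: 24 {[(3S,3aS,4R,7S,7aS)-7-bromo-3-[(1E)-2,6-dimethylhepta-1,5-dien-1-yl]-4,7a-dimethyloctahydro-1H-inden-4-yl]oxy}triethylsilane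
Conditions: i-PrPPh3I (1.5 equiv), n-BuLi (1.4 equiv), THF, 0 °C; then 23, −78 → 23 °C
Reagents that add atoms: isopropyltriphenylphosphonium iodide, CC(C)[P+](c1ccccc1)(c1ccccc1)c1ccccc1.[I-]
Why: Wittig olefination with the non-stabilised isopropylidene ylide, which raises no geometric issue because the new alkene carbon carries two methyl groups.

Step 15
Reactants: 24
Product: 25 (3S,3aS,4R,7S,7aS)-7-bromo-3-[(1E)-2,6-dimethylhepta-1,5-dien-1-yl]-4,7a-dimethyloctahydro-1H-inden-4-ol (target)
Conditions: Bu4NF (3 equiv), THF, 23 → 45 °C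
Reagents that add atoms: none
Why: Fluoride-induced desilylation, compatible with the two trisubstituted alkenes and with the equatorial bromide, which is neopentyl-like toward substitution and has no anti-periplanar hydrogen for elimination.

Compound list
1 | 2-methoxy-5-methyl-1,4-benzoquinone | COC1=CC(=O)C(C)=CC1=O | starting material
2 | buta-1,3-diene | C=CC=C | starting material
3 | (4aS,8aR)-2-methoxy-4a-methyl-4a,5,8,8a-tetrahydronaphthalene-1,4-dione (cis-fused) | C1=CC[C@]2(C)C(=O)C=C(OC)C(=O)[C@@H]2C1 | intermediate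
4 | sodium (4aS)-2-methoxy-4a-methyl-4-oxo-4,4a,5,8-tetrahydronaphthalen-1-olate | C1=CC[C@]2(C)C(=O)C=C(OC)C([O-])=C2C1.[Na+] | intermediate (not isolated)
5 | (4aS,8aS)-2-methoxy-4a-methyl-4a,5,8,8a-tetrahydronaphthalene-1,4-dione (trans-fused) | C1=CC[C@]2(C)C(=O)C=C(OC)C(=O)[C@H]2C1 | intermediate
6 | (4aS,8aS)-2-methoxy-4a-methyl-2,3,4a,5,8,8a-hexahydronaphthalene-1,4-dione (C2 epimers) | C1=CC[C@]2(C)C(=O)CC(OC)C(=O)[C@H]2C1 | intermediate (not isolated)
7 | (4aS,8aS)-4a-methyl-2,3,4a,5,8,8a-hexahydronaphthalene-1,4-dione | C1=CC[C@]2(C)C(=O)CCC(=O)[C@H]2C1 | intermediate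
8 | (4R,4aS,8aS)-4-hydroxy-4,8a-dimethyl-3,4,4a,5,8,8a-hexahydronaphthalen-1(2H)-one | C1=CC[C@]2(C)C(=O)CC[C@@](C)(O)[C@H]2C1 | intermediate
9 | (4R,4aS,8aS)-4,8a-dimethyl-4-(triethylsilyloxy)-3,4,4a,5,8,8a-hexahydronaphthalen-1(2H)-one | C1=CC[C@]2(C)C(=O)CC[C@@](C)(O[Si](CC)(CC)CC)[C@H]2C1 | intermediate
10 | (4R,4aS,8aS)-4,8a-dimethyl-4-(triethylsilyloxy)-3,4,4a,5,8,8a-hexahydronaphthalen-1-yl trifluoromethanesulfonate | C1=CC[C@]2(C)C(OS(=O)(=O)C(F)(F)F)=CC[C@@](C)(O[Si](CC)(CC)CC)[C@H]2C1 | intermediate
11 | (4R,4aS,8aS)-1-bromo-4,8a-dimethyl-4-(triethylsilyloxy)-3,4,4a,5,8,8a-hexahydronaphthalene | C1=CC[C@]2(C)C(Br)=CC[C@@](C)(O[Si](CC)(CC)CC)[C@H]2C1 | intermediate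
12 | (1S,4R,4aS,8aS)-1-bromo-4,8a-dimethyl-4-(triethylsilyloxy)-1,2,3,4,4a,5,8,8a-octahydronaphthalene (key-step precursor, silyl ether of the trans-fused bromodecalinol) | C1=CC[C@]2(C)[C@@H](Br)CC[C@@](C)(O[Si](CC)(CC)CC)[C@H]2C1 | intermediate
13 | ozonide (1,2,4-trioxolane across the former alkene carbons) of 12, acetal carbons undefined | O1OC2C[C@]3(C)[C@@H](Br)CC[C@@](C)(O[Si](CC)(CC)CC)[C@H]3CC1O2 | intermediate (not isolated)
14 | 2-[(1S,2S,5R,6S)-2-bromo-1,5-dimethyl-6-(2-oxoethyl)-5-(triethylsilyloxy)cyclohexyl]acetaldehyde | O=CC[C@]1(C)[C@@H](Br)CC[C@@](C)(O[Si](CC)(CC)CC)[C@H]1CC=O | intermediate (not isolated)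
15 | (3aS,4R,7S,7aS)-7-bromo-4,7a-dimethyl-4-(triethylsilyloxy)-3a,4,5,6,7,7a-hexahydro-1H-indene-3-carbaldehyde (key-step product, C2=C3) | O=CC1=CC[C@]2(C)[C@@H](Br)CC[C@@](C)(O[Si](CC)(CC)CC)[C@@H]12 | intermediate
16 | (3S,3aS,4R,7S,7aS)-7-bromo-4,7a-dimethyl-4-(triethylsilyloxy)octahydro-1H-indene-3-carbaldehyde (formyl trans to H-3a) | O=C[C@H]1CC[C@]2(C)[C@@H](Br)CC[C@@](C)(O[Si](CC)(CC)CC)[C@@H]12 | intermediate (not isolated)
17 | (3R,3aS,4R,7S,7aS)-7-bromo-4,7a-dimethyl-4-(triethylsilyloxy)octahydro-1H-indene-3-carbaldehyde (formyl cis to H-3a) | O=C[C@@H]1CC[C@]2(C)[C@@H](Br)CC[C@@](C)(O[Si](CC)(CC)CC)[C@@H]12 | intermediate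
18 | 1-[(3R,3aS,4R,7S,7aS)-7-bromo-4,7a-dimethyl-4-(triethylsilyloxy)octahydro-1H-inden-3-yl]-2-methylprop-2-en-1-ol (carbinol epimers) | CC(=C)C(O)[C@@H]1CC[C@]2(C)[C@@H](Br)CC[C@@](C)(O[Si](CC)(CC)CC)[C@@H]12 | intermediate
19 | triethyl orthoacetate | CCOC(C)(OCC)OCC | starting material
20 | mixed orthoester: 18 with its hydroxyl replaced by O–C(CH3)(OEt)2 | CC(=C)C(OC(C)(OCC)OCC)[C@@H]1CC[C@]2(C)[C@@H](Br)CC[C@@](C)(O[Si](CC)(CC)CC)[C@@H]12 | intermediate (not isolated)
21 | ketene acetal: 18 with its hydroxyl replaced by O–C(=CH2)OEt | CC(=C)C(OC(=C)OCC)[C@@H]1CC[C@]2(C)[C@@H](Br)CC[C@@](C)(O[Si](CC)(CC)CC)[C@@H]12 | intermediate (not isolated)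
22 | ethyl (4E)-5-[(3S,3aS,4R,7S,7aS)-7-bromo-4,7a-dimethyl-4-(triethylsilyloxy)octahydro-1H-inden-3-yl]-4-methylpent-4-enoate | CCOC(=O)CC/C(C)=C/[C@@H]1CC[C@]2(C)[C@@H](Br)CC[C@@](C)(O[Si](CC)(CC)CC)[C@@H]12 | intermediate
23 | (4E)-5-[(3S,3aS,4R,7S,7aS)-7-bromo-4,7a-dimethyl-4-(triethylsilyloxy)octahydro-1H-inden-3-yl]-4-methylpent-4-enal | O=CCC/C(C)=C/[C@@H]1CC[C@]2(C)[C@@H](Br)CC[C@@](C)(O[Si](CC)(CC)CC)[C@@H]12 | intermediate
24 | {[(3S,3aS,4R,7S,7aS)-7-bromo-3-[(1E)-2,6-dimethylhepta-1,5-dien-1-yl]-4,7a-dimethyloctahydro-1H-inden-4-yl]oxy}triethylsilane | CC(C)=CCC/C(C)=C/[C@@H]1CC[C@]2(C)[C@@H](Br)CC[C@@](C)(O[Si](CC)(CC)CC)[C@@H]12 | intermediate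
25 | (3S,3aS,4R,7S,7aS)-7-bromo-3-[(1E)-2,6-dimethylhepta-1,5-dien-1-yl]-4,7a-dimethyloctahydro-1H-inden-4-ol | CC(C)=CCC/C(C)=C/[C@@H]1CC[C@]2(C)[C@@H](Br)CC[C@@](C)(O)[C@@H]12 | target

Total step count: 15. Longest linear sequence: 15 steps (1 and 2 to 25; 19 enters in step 12).

Steps most likely to fail

Step 9. Enamine formation and C–C bond formation may proceed from the C7a arm, or from both arms, so that the formyl group ends on C1 instead of C3. The fallback closes the ring by alkene metathesis instead of aldol condensation and uses the C4 hydroxyl to tell the two arms apart. It sets out from 12. Desilylation (Bu4NF, THF) gives the free carbinol (1S,4R,4aS,8aS)-1-bromo-4,8a-dimethyl-1,2,3,4,4a,5,8,8a-octahydronaphthalen-4-ol F1. Ozonolysis (O3, CH2Cl2, −78 °C; Me2S) then gives the lactol aldehyde F2, in which the C3a-arm aldehyde is held by the C4 oxygen as a five-membered lactol and only the C7a arm is a free aldehyde. Methylenation of that free aldehyde (Ph3P=CH2, THF, −78 °C, lactol closed) gives the allyl lactol F3. Mannich methylenation at C3 of the lactol-masked aldehyde (dimethylmethyleneiminium iodide, Et3N, CH2Cl2) gives the α-methylene lactol F4. Ring-closing metathesis (second-generation Grubbs catalyst, [1,3-bis(2,4,6-trimethylphenyl)imidazolidin-2-ylidene]dichloro(benzylidene)(tricyclohexylphosphine)ruthenium, toluene, 80 °C) joins C2 to C3 with loss of ethene and gives the hydroxy enal F5, with the regiochemistry fixed by construction. Silylation (Et3SiOTf, 2,6-lutidine) comes back to the route at 15.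

Step 8. Hydrogen-atom transfer may also reach the cyclohexene (over-reduction), or bromine may be lost by radical reduction. The fallback removes the second alkene before the radical step. It sets out from 11. Dihydroxylation (OsO4 cat., N-methylmorpholine N-oxide, acetone/H2O) should touch only the electron-richer, unhindered cyclohexene, on the face anti to the angular methyl, and give the bromoalkene diol F6. The same hydrogen-atom-transfer hydrogenation (Mn(dpm)3, PhSiH3, t-BuOOH, i-PrOH), now with a single alkene, gives the bromo diol F7. Glycol cleavage (NaIO4, THF/H2O) comes back to the route at seco-dialdehyde 14, which is taken through the amine-salt condensation of step 9 to 15.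

Step 4. The two ketones may not be discriminated well enough (attack at the carbonyl next to the quaternary carbon, double addition), or enolisation may epimerise the ring fusion. The fallback moves the methyl addition to the stage where the two carbonyls differ electronically. It sets out from 5. Addition of MeMgBr/CeCl3 (THF, −78 °C) should occur only at the ketone carbonyl next to C8a, the other being a vinylogous ester, with the same facial course, and give the carbinol F8. Dissolving-metal reduction (Li, NH3/THF, t-BuOH, −78 °C; NH4Cl) then expels methoxide from the β-methoxy enone and saturates the resulting enone, coming back to the route at 8.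

Further compounds
F1 | step 9 | (1S,4R,4aS,8aS)-1-bromo-4,8a-dimethyl-1,2,3,4,4a,5,8,8a-octahydronaphthalen-4-ol | C1=CC[C@]2(C)[C@@H](Br)CC[C@@](C)(O)[C@H]2C1
F2 | step 9 | 2-[5-bromo-2-hydroxy-4,7a-dimethyloctahydro-1-benzofuran-4-yl]acetaldehyde (ring stereocentres as in 12, lactol carbon as a mixture) | O=CC[C@]1(C)[C@@H](Br)CC[C@@]2(C)OC(O)C[C@@H]12
F3 | step 9 | 4-allyl-5-bromo-4,7a-dimethyloctahydro-1-benzofuran-2-ol (ring stereocentres as in 12, lactol carbon as a mixture) | C=CC[C@]1(C)[C@@H](Br)CC[C@@]2(C)OC(O)C[C@@H]12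
F4 | step 9 | 4-allyl-5-bromo-4,7a-dimethyl-3-methyleneoctahydro-1-benzofuran-2-ol (ring stereocentres as in 12, lactol carbon as a mixture) | C=CC[C@]1(C)[C@@H](Br)CC[C@@]2(C)OC(O)C(=C)[C@@H]12
F5 | step 9 | (3aS,4R,7S,7aS)-7-bromo-4-hydroxy-4,7a-dimethyl-3a,4,5,6,7,7a-hexahydro-1H-indene-3-carbaldehyde | O=CC1=CC[C@]2(C)[C@@H](Br)CC[C@@](C)(O)[C@@H]12
F6 | step 8 | 6,7-cis-diol of 11 (both hydroxyls anti to the angular methyl; other centres as in 11) | O[C@@H]1[C@H](O)C[C@]2(C)C(Br)=CC[C@@](C)(O[Si](CC)(CC)CC)[C@H]2C1
F7 | step 8 | 6,7-cis-diol of 12 (both hydroxyls anti to the angular methyl; other centres as in 12) | O[C@@H]1[C@H](O)C[C@]2(C)[C@@H](Br)CC[C@@](C)(O[Si](CC)(CC)CC)[C@H]2C1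
F8 | step 4 | (4S,4aS,8aS)-4-hydroxy-3-methoxy-4,8a-dimethyl-4a,5,8,8a-tetrahydronaphthalen-1(4H)-one | C1=CC[C@]2(C)C(=O)C=C(OC)[C@@](C)(O)[C@H]2C1
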